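The data were computed for an exercise, noise included.

The closed, stirred vessel held 0.10 M starting material and 0.0300 M protic impurity, and I wanted the height and time of its target maximum. Two earlier runs bracketed that [protic impurity].

| setting | spring | dawn | flask |
|---|---|---|---|
| starting material | 0.10 M | 0.10 M | 0.10 M |
| protic impurity | 0.015 M | 0.060 M | 0.0300 M |
| remark | run made earlier | run made earlier |  |
| time |  |  | 6.0 min |

| run | time / min | target / % | starting material / % |
|---|---|---|---|
| spring | 0.167 | 44.0 | 1.0 |
| spring | 0.333 | 54.4 | 0.1 |
| spring | 0.667 | 44.4 | 0 |
| spring | 1.33 | 19.2 | 0 |
| spring | 3.00 | 0.3 | 0 |
| spring | 6.00 | 0.8 | 0 |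
| dawn | 0.167 | 41.1 | 1.3 |
| dawn | 0.333 | 48.9 | 0 |
| dawn | 0.667 | 41.4 | 1.0 |
| dawn | 1.33 | 15.9 | 0.8 |
| dawn | 3.00 | 1.5 | 0 |
| dawn | 6.00 | 0 | 0.2 |

(readings scatter by 1 percentage point)

- in percentages every species weighs as the starting material in it: one side product counts as two
- the earlier runs were read with a standard deviation of 1 percentage point
- on the list of suspects stand: starting material <-> intermediate A; intermediate A <-> intermediate B; starting material <-> intermediate C; intermediate A -> intermediate D; intermediate D <-> intermediate E; intermediate C -> target; target -> intermediate D; intermediate A <-> intermediate C; starting material + protic impurity -> quenched substrate; starting material + intermediate D -> side product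

- time, not beyond 6.0 min, at which the flask holds most target
- the amount of target, in percent of the starting material charged, at that time

In the spring run the target read highest at 0.333 min, but that was merely a sampling time, so I doubted it was the top. Between 0.667 min and 1.33 min the spring readings of the target fell at 1.26 /min, a lifetime of 0.794 min. I treated the spring curve as consecutive first-order steps and peeled the 0.333 min reading off that extrapolated fall, which gave an estimated formation constant of 6.15 /min and an estimated top at 0.324 min. That lay 0.00900 min before the sampled reading, so I let the reading stand for the spring top, and I took 0.324 min for the flask, since the dawn run also read highest at 0.333 min.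

For the height, the spring and dawn readings at 0.333 min suggested a fractional loss of 2.25 /M. But their difference of 5.5 percentage points carries a scatter of 1.4 points. Pooling the first 3 readings of each run gave 1.77 /M, my skim: the fraction of the target height lost per molar of added protic impurity, at 0.10 M starting material. Two runs cannot test a straight line, but the flask lies between them. From the spring reading, the skim put the flask at 53.0%.

The forecast gave 53% at 0.37 min: “Quenching therefore only skims starting material, with the loss roughly proportional to impurity”. Its height matched mine, while my time was earlier.

The flask gave 53.1% at 0.339 min.

    starting material ⇌ intermediate A (K = 0.460, k = 0.0890 /s)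
    intermediate A ⇌ intermediate B (K = 0.500, k = 0.0440 /s)
    starting material ⇌ intermediate C (K = 21.0, k = 1.10 /s)
    intermediate A → intermediate D (k = 1.70 /s)
    intermediate D ⇌ intermediate E (K = 1.40, k = 0.0230 /s)
    intermediate C → target (k = 0.0950 /s)
    target → intermediate D (k = 0.0220 /s)
    intermediate A ⇌ intermediate C (k = 0.120 /s)
    starting material + protic impurity → quenched substrate (k = 2.40 /M/s)
    starting material + intermediate D → side product (k = 0.520 /M/s)

At that time the flask held 7.01% of the charged starting material as quenched substrate and 76.6% of the protic impurity's own charge. Starting from this flask's height, the skim put the same flask with 0.075 M protic impurity at 48.9%, and that neighbouring flask reached 48.2%.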